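At early times in the winter run the substrate stood at 76.2% after 6.00 min and 75.4% after 15.0 min, while the target read 0%. About a quarter of the charge had left the substrate without becoming target, and I read this as a fast passage into the dormant form. The mean of those two readings is 75.8%, and I took this reading as substrate over substrate plus dormant form, the free share. So in this flask I expected the substrate to equal the free share times what target and over-reacted product leave of the charge.

the same everywhere: substrate 0.30 M

| run | reagent in the second phase | protic impurity | remark | time | volume of the second phase over the first |
|---|---|---|---|---|---|
| winter | 0.75 M | 6 mM | the very flask that is asked about, followed so far |  |  |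
| flask | 0.750 M | 6.00 mM |  | 6.0 h | 1.0 |

- winter (time / min: target / %, substrate / %): 6.00: 0.1, 76.2; 15.0: 0, 75.4; 30.0: 1.9, 73.9; 50.0: 5.4, 71.6; 60.0: 5.5, 71.4; 80.0: 9.2, 69.2; 120: 15.0, 63.4

(each reading ± 0.5 percentage points)

- in the second phase: reagent in the second phase; everything else is in the first
- charges count per volume of the first phase; a concentration in a rate is the amount of a species over the volume of its own phase; every rate counts per litre of the first phase
- what was read earlier has a scatter of 0.5 percentage points, one standard deviation
- reactions considered so far: reagent in the reaction phase <-> reagent in the second phase; reagent in the reaction phase + protic impurity -> quenched reagent; reagent in the reaction phase + target -> over-reacted product; reagent in the reaction phase -> decomposed reagent; substrate + reagent in the reaction phase -> target; substrate <-> dormant form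
- the earlier runs hold the two phases in the same ratio of volumes as the flask asked about

- delta: doubling the amount of reagent in the second phase, all else as stated
- eta: doubling the transfer coefficient of the reagent in the second phase, all else as stated

- the target standing at 6.0 h, as a percentage of the substrate charged
- the change that raises the amount of target at 6.0 h, in percent of the substrate charged most ("none" if none brings more than 2 percentage points) (delta / eta / none)
- amount of target at 6.0 h, in percent of the substrate charged, after delta

How fast did that pool of substrate and dormant form empty? From 30.0 min to 120 min the target rose from 1.9% to 15.0%. Treating the step as pseudo-first-order, with steady reagent in the reaction phase, I read a pool constant of 0.0956 h⁻¹. Carried exponentially to 6.0 h, it put target plus over-reacted product at 42.0%. If delta doubled that constant, the remaining pool would be squared, giving 66.4%, so I chose delta.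

The forecast, reckoned differently, gave 40%, delta and 68%, holding that “reagent supply across the phases appears to limit the rate”.

The flask gave 36.5%. Delta gained 16 percentage points and eta 2.2 points, so the best change was delta, but delta reached 52.9%, which is 15 points below the forecast.

    reagent in the reaction phase ⇌ reagent in the second phase, rate k1*([reagent in the reaction phase] - [reagent in the second phase]/K1) per volume of the first phase (partition coefficient = 1.40, kL = 2.30 × 10⁻⁴ s⁻¹)
    reagent in the reaction phase + protic impurity → quenched reagent (k = 0.210 M⁻¹ s⁻¹)
    reagent in the reaction phase + target → over-reacted product (k = 4.90 × 10⁻⁵ M⁻¹ s⁻¹)
    reagent in the reaction phase → decomposed reagent (k = 7.30 × 10⁻⁵ s⁻¹)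
    substrate + reagent in the reaction phase → target (k = 1.90 × 10⁻⁴ M⁻¹ s⁻¹)
    substrate ⇌ dormant form (K = 0.320, k = 0.00200 s⁻¹)

In the flask the reagent in the second phase fell to 46.1% of its charge by 3.00 h and 30.4% by 6.00 h, while the reagent in the reaction phase went from 0.186 M to 0.126 M. By 6.00 h the flask held more decomposed reagent, 0.260 M, than target, 0.109 M. The free share applied to what target and over-reacted product left gives 45.5% substrate at 6.00 h, where 45.4% stood. For the same flask read at 10 h, with target at 44.7% and over-reacted product at 6.38%, it gives 37.1%, and the substrate stood at 37.1%.

The numbers in the tables were generated by integration for substances that don't exist; scatter was added.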